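The plan rests on opening the dihydropyran ring of the chroman at two bonds, C4–C4a and O1–C2. This reveals two achiral, commercial compounds: 2,3-dimethylhydroquinone and the C45 allylic alcohol solanesol, whose first isoprene unit supplies C4, C3, C2 and the 2-methyl group. The key step copies the biosynthesis (prenylation, then cyclase ring closure) in one flask: a confined chiral Brønsted acid joins the allylic CH2 to the arene and then adds the neighbouring phenol oxygen to the methyl-bearing alkene carbon, which sets the only stereocentre. It exploits the twofold symmetry of the hydroquinone ring, whose two free carbons and two hydroxyls are equivalent, and the tertiary, cation-stabilising nature of C2.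

Key step: step 1

Assumption: the chiral acid (IDPi, the imidodiphosphorimidate HN[P(=NSO2CF3)(O2-binaphthyl)]2 built from two 3,3'-diaryl-1,1'-bi-2-naphthol units) is bought or made outside the route. Which of its two antipodes gives the (2R)-chroman has to be settled by experiment, and the route is written for that antipode.

Step 1
Reactants: 1 2,3-dimethylhydroquinone (2,3-dimethylbenzene-1,4-diol); 2 all-E-solanesol (the C45 nonaprenol, all eight stereogenic double bonds E)
Product: 4 (2R)-plastochromanol-8, via plastoquinol-9 3 (not isolated)
Conditions: chiral IDPi acid (5 mol %), 1 (3 equiv), 2 added slowly, CHCl3, 5 Å MS, 0 to 40 °C, Ar, dark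
Reagents that add atoms: none
Why: Proposed new method: the strong chiral acid ionises allylic alcohol 2 to the (2E)-solanesyl cation, whose primary terminus alkylates one of the two equivalent free ring carbons of 1 (Friedel–Crafts allylation, CH2–aryl bond) to give 3; the same acid then protonates the CH carbon of the first side-chain alkene of 3 while the ortho phenol oxygen adds anti to the methyl-bearing carbon in a concerted but asynchronous hydroalkoxylation (O–C bond). The closest known reaction types are the BF3·OEt2- or ZnCl2-mediated condensation of hydroquinones with isoprenoid allylic alcohols, which gives racemic chromanols, and the imidodiphosphorimidate-catalysed asymmetric intramolecular hydroalkoxylation of unactivated alkenes to 2-alkyl-2-methyl cyclic ethers; their merger on a phenol nucleophile and a polyene is untested. The dihydropyran ring closes in the 6-endo-trig mode with Markovnikov regiochemistry. The C2 stereocentre is under catalyst control: in the confined ion pair the (E)-alkene should sit with its methyl group against a 3,3'-aryl wall and its long chain in the open channel, and the catalyst antipode is chosen so that oxygen adds to the Re face of the methyl-bearing carbon (priorities =CH > CH2 > CH3), which gives (R). The step needs mono-C-allylation, secured by excess of symmetric 1 and slow addition of 2; retention of the (E)-alkene, secured by a tight ion pair in a non-polar, non-fluorinated solvent; and reaction at one alkene out of nine, secured because only the first alkene has a phenol placed for nucleophile-assisted proton transfer, while each remote alkene would have to form an unassisted tertiary cation.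

Compound list
1 | 2,3-dimethylhydroquinone (2,3-dimethylbenzene-1,4-diol) | Cc1c(C)c(O)ccc1O | starting material
2 | all-E-solanesol, (2E,6E,10E,14E,18E,22E,26E,30E)-3,7,11,15,19,23,27,31,35-nonamethylhexatriaconta-2,6,10,14,18,22,26,30,34-nonaen-1-ol | CC(C)=CCC/C(C)=C/CC/C(C)=C/CC/C(C)=C/CC/C(C)=C/CC/C(C)=C/CC/C(C)=C/CC/C(C)=C/CC/C(C)=C/CO | starting material
3 | plastoquinol-9, 2,3-dimethyl-5-[(all-E)-solanesyl]benzene-1,4-diol | CC(C)=CCC/C(C)=C/CC/C(C)=C/CC/C(C)=C/CC/C(C)=C/CC/C(C)=C/CC/C(C)=C/CC/C(C)=C/CC/C(C)=C/Cc1cc(O)c(C)c(C)c1O | intermediate
4 | plastochromanol-8, (2R)-2,7,8-trimethyl-2-[(3E,7E,11E,15E,19E,23E,27E)-4,8,12,16,20,24,28,32-octamethyltritriaconta-3,7,11,15,19,23,27,31-octaen-1-yl]chroman-6-ol | CC(C)=CCC/C(C)=C/CC/C(C)=C/CC/C(C)=C/CC/C(C)=C/CC/C(C)=C/CC/C(C)=C/CC/C(C)=C/CC[C@]1(C)CCc2cc(O)c(C)c(C)c2O1 | target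

Total step count: 1
Longest linear sequence: 1 step

Steps most likely to fail: the route has a single step, so it is the only entry.

Step 1 (bears the label "Proposed new method:"). Several processes may go wrong:
- poor facial selectivity in the oxygen delivery to the alkene, which would lower the enantiomeric purity;
- protonation of remote alkenes, followed by cation–olefin cyclisation or double-bond migration in the chain;
- loss of the (E)-geometry of the allyl cation before the C–C bond forms;
- a second allylation at the free ring carbon of the product.

Fallback (known chemistry; sets out from 1 and 2 and comes back at 4): the asymmetric catalyst is given up and the same two-bond annulation is run in its classical racemic form, with excess 1 and 2 and BF3·OEt2 in dioxane at room temperature and then 50 °C under argon. This should give racemic plastochromanol-8, that is 4 together with its mirror image (2S)-plastochromanol-8 F1. The two enantiomers are then separated by preparative HPLC on a cellulose tris(3,5-dimethylphenylcarbamate) phase with hexane/2-propanol; 4 is collected and F1 is set aside.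

Further compounds
F1 | step 1 | (2S)-plastochromanol-8 | CC(C)=CCC/C(C)=C/CC/C(C)=C/CC/C(C)=C/CC/C(C)=C/CC/C(C)=C/CC/C(C)=C/CC/C(C)=C/CC[C@@]1(C)CCc2cc(O)c(C)c(C)c2O1
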